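**Retrosynthetic overview**
- Last operation: the three phenols are unmasked from the tri-O-methyl lactone with BBr3.
- The lactone ring is the only ring that is built. It closes onto the phenol oxygen that the C8 ketone itself unmasks (ketone-directed BCl3 cleavage). This follows Friedel–Crafts acylation of the symmetric trimethoxyphenyl ring and fixes 8-acyl over 6-acyl.
- Key disconnection C4–C4a: a chiral copper homoenolate is arylated through palladium by 2-bromo-1,3,5-trimethoxybenzene. The homoenolate is β-cuprated tert-butyl 4-methoxycinnamate, made by CuH addition with reversed regiochemistry. Two acceptor carbons are joined and C4 is set in the same step.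
- The cinnamate comes from 4-bromoanisole and tert-butyl acrylate (Heck).
- Ring order: the three benzene rings are bought, and the lactone ring is formed in step 3.

Assumption: (R,R)-Ph-BPE is written as the ligand hand that leads to (S)-7. The sense is assigned by analogy and checked on the first run by chiral HPLC. The equally available mirror-image ligand is used if the antipode appears.

**Step 1**
Reactants: 1 4-bromoanisole; 2 tert-butyl acrylate
Product: 3 tert-butyl (E)-3-(4-methoxyphenyl)prop-2-enoate
Conditions: Pd(OAc)2 (1 mol %), P(o-tol)3 (2 mol %), NaOAc, DMF, 120 °C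
Reagents that add atoms: none
Why: Mizoroki–Heck reaction, in which zerovalent palladium inserts into the C–Br bond, syn carbopalladation occurs at the acrylate terminus and syn β-hydride elimination gives only the E-cinnamate; no stereocentre is made.

**Step 2 (key step)**
Reactants: 3 tert-butyl (E)-3-(4-methoxyphenyl)prop-2-enoate (1.5 equiv); 4 2-bromo-1,3,5-trimethoxybenzene
Product: 7 tert-butyl (S)-3-(4-methoxyphenyl)-3-(2,4,6-trimethoxyphenyl)propanoate, via copper homoenolate 5 (not isolated), via arylpalladium bromide 6 (not isolated)
Conditions: Cu(OAc)2 (5 mol %), (R,R)-Ph-BPE (5.5 mol %), [Pd(cinnamyl)Cl]2 (2.5 mol %), BrettPhos (5.5 mol %), MePh2SiH, NaOSiMe3, THF, rt to 40 °C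
Reagents that add atoms: none
Why: Proposed new method: (Ph-BPE)CuH is known to add to tert-butyl cinnamates with reversed regiochemistry (hydride to the α-carbon, copper to the benzylic β-carbon), so the enantio-determining syn-hydrocupration gives (R)-5, a monovalent-copper homoenolate whose normally electrophilic β-carbon is now the nucleophile; enantioenriched benzylic copper species are also known to pass their alkyl group stereospecifically, with inversion, to an arylpalladium bromide, so 5 should be intercepted by 6 (zerovalent palladium inserted into 4), and retentive reductive elimination from divalent palladium then joins two carbons that are both acceptors in their parent compounds and sets C4 as (S); the closest known reaction types are the CuH-catalysed β-amination of cinnamates and the enantioselective CuH/Pd dual-catalytic hydroarylation of vinylarenes.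

**Step 3**
Reactants: 7 tert-butyl (S)-3-(4-methoxyphenyl)-3-(2,4,6-trimethoxyphenyl)propanoate; 8 3-phenylpropanoyl chloride
Product: 11 (S)-5,7-dimethoxy-4-(4-methoxyphenyl)-8-(3-phenylpropanoyl)-3,4-dihydro-2H-chromen-2-one, via aryl ketone 9 (not isolated), via hydroxy acid 10 (not isolated)
Conditions: SnCl4, CH2Cl2, −78 to −30 °C; then BCl3 (5 equiv), −30 °C to rt; aq. HCl; crude, TsOH·H2O (cat.), PhMe, molecular sieves, 80 °C
Reagents that add atoms: none
Why: Friedel–Crafts acylation goes only to ring A, whose two free positions are equivalent so one isomer forms, and BCl3 then cleaves the tert-butyl ester and the one methyl ether that is both chelated to the new ketone and squeezed between two ortho substituents (chelation-controlled, hindered-ether demethylation), so the only free phenol beside the side chain is the one ortho to the acyl group and acid-catalysed lactonisation can give only the 8-acyl lactone; C4 is untouched, and any 7-OH congener from a second cleavage converges in step 4.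

**Step 4**
Reactants: 11 (S)-5,7-dimethoxy-4-(4-methoxyphenyl)-8-(3-phenylpropanoyl)-3,4-dihydro-2H-chromen-2-one
Product: 12 (S)-5,7-dihydroxy-4-(4-hydroxyphenyl)-8-(3-phenylpropanoyl)-3,4-dihydro-2H-chromen-2-one (CNP0383109.1)
Conditions: BBr3 (8 equiv), CH2Cl2, −78 °C to rt; ice-water quench
Reagents that add atoms: none
Why: BBr3 aryl methyl ether cleavage (adduct formation, then bromide attack at methyl) removes all three methyl groups while the aryl lactone and the ketone survive, the acyl group cannot slip from O1 to O5 without prior ring opening because the two oxygens lie on opposite sides of C4a, and C4 keeps its configuration because ring A is now deactivated towards ipso-protonation.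

**Compound list**
1 | 4-bromoanisole | COc1ccc(Br)cc1 | starting material
2 | tert-butyl acrylate | C=CC(=O)OC(C)(C)C | starting material
3 | tert-butyl (E)-3-(4-methoxyphenyl)prop-2-enoate | COc1ccc(/C=C/C(=O)OC(C)(C)C)cc1 | intermediate
4 | 2-bromo-1,3,5-trimethoxybenzene | COc1cc(OC)c(Br)c(OC)c1 | starting material
5 | tert-butyl (R)-3-cuprio-3-(4-methoxyphenyl)propanoate, monovalent copper carrying Ph-BPE (ligand not drawn) | CC(C)(C)OC(=O)C[C@H](c1ccc(OC)cc1)[Cu] | intermediate
6 | bromo(2,4,6-trimethoxyphenyl)palladium, divalent palladium carrying BrettPhos (ligand not drawn) | COc1cc(OC)c([Pd]Br)c(OC)c1 | intermediate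
7 | tert-butyl (S)-3-(4-methoxyphenyl)-3-(2,4,6-trimethoxyphenyl)propanoate | CC(C)(C)OC(=O)C[C@@H](c1ccc(OC)cc1)c1c(OC)cc(OC)cc1OC | intermediate
8 | 3-phenylpropanoyl chloride | O=C(Cl)CCc1ccccc1 | starting material
9 | tert-butyl (S)-3-(4-methoxyphenyl)-3-[2,4,6-trimethoxy-3-(3-phenylpropanoyl)phenyl]propanoate | CC(C)(C)OC(=O)C[C@@H](c1ccc(OC)cc1)c1c(OC)cc(OC)c(C(=O)CCc2ccccc2)c1OC | intermediate
10 | (S)-3-[2-hydroxy-4,6-dimethoxy-3-(3-phenylpropanoyl)phenyl]-3-(4-methoxyphenyl)propanoic acid | OC(=O)C[C@@H](c1ccc(OC)cc1)c1c(OC)cc(OC)c(C(=O)CCc2ccccc2)c1O | intermediate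
11 | (S)-5,7-dimethoxy-4-(4-methoxyphenyl)-8-(3-phenylpropanoyl)-3,4-dihydro-2H-chromen-2-one | O=C1C[C@@H](c2ccc(OC)cc2)c2c(OC)cc(OC)c(C(=O)CCc3ccccc3)c2O1 | intermediate
12 | (S)-5,7-dihydroxy-4-(4-hydroxyphenyl)-8-(3-phenylpropanoyl)-3,4-dihydro-2H-chromen-2-one | O=C1C[C@@H](c2ccc(O)cc2)c2c(O)cc(O)c(C(=O)CCc3ccccc3)c2O1 | target

**Total step count:** 4. **Longest linear sequence:** 4 (1 → 3 → 7 → 11 → 12).

**Steps most likely to fail**

*Step 2 (highest risk).*
- The doubly ortho-substituted, electron-rich bromide 4 may insert and transmetalate too slowly. In that case 5 would drain to the plain saturated ester.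
- The diphosphine may also wander from copper to palladium.

The fallback sets out from 4 and 2 and comes back at 7. It puts the crowded ring in place first and sets the stereocentre in a separate C–B bond formation.
- Heck coupling of 4 with 2 (Pd(OAc)2, P(t-Bu)3·HBF4, Cs2CO3, dioxane, 110 °C) gives tert-butyl (E)-3-(2,4,6-trimethoxyphenyl)prop-2-enoate F1.
- Copper-catalysed enantioselective conjugate borylation follows (CuCl, NaOt-Bu, Josiphos-type ligand of the hand that gives R, B2pin2, MeOH, THF). It gives the isolable boron homoenolate tert-butyl (R)-3-(4,4,5,5-tetramethyl-1,3,2-dioxaborolan-2-yl)-3-(2,4,6-trimethoxyphenyl)propanoate F2.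
- A stereoretentive Suzuki–Miyaura coupling of this secondary benzylic boronate with bought, unhindered 4-iodoanisole (Pd2(dba)3, PPh3, Ag2O, DME, 85 °C) delivers 7.

*Step 3.*
- Before the ketone is in place, ring A is extremely electron-rich. Lewis or Brønsted acid could protonate it at the carbon bearing C4 and expel the anisyl-stabilised cation. That would cleave the bond or erode the ee.
- Released tert-butyl cation could also alkylate ring A.

The fallback sets out from 7 and comes back at 9. It builds the ketone without an acylium ion.
- Vilsmeier–Haack formylation (POCl3, DMF, 0 °C to rt, then aq. NaOAc) gives tert-butyl (S)-3-(3-formyl-2,4,6-trimethoxyphenyl)-3-(4-methoxyphenyl)propanoate F3.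
- 2-Phenylethylmagnesium bromide (THF, −78 °C) adds to the aldehyde only. It gives tert-butyl (3S)-3-[3-(1-hydroxy-3-phenylpropyl)-2,4,6-trimethoxyphenyl]-3-(4-methoxyphenyl)propanoate F4 as an inconsequential pair of carbinol epimers.
- Dess–Martin oxidation gives 9, now isolated, which enters the BCl3 and lactonisation part of step 3.

*Step 4.*
- BBr3 might open the aryl lactone. Once all phenols are free, re-closure could partly give the 6-acyl isomer.

The fallback sets out from 7 and comes back at 12. It removes the methyl groups while any such scrambling is degenerate.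
- BBr3 (CH2Cl2, −78 °C to rt) on 7 gives (S)-5,7-dihydroxy-4-(4-hydroxyphenyl)-3,4-dihydro-2H-chromen-2-one F5. Both ortho oxygens are equivalent here, so only one lactone exists.
- Friedel–Crafts/Fries acylation with 8 (AlCl3, CH2Cl2/PhNO2, 40 °C) puts the acyl group at C8. This is the position preferred in the 5,7-dihydroxy-4-substituted coumarin series. The minor C6 isomer is removed by chromatography.

**Further compounds**
F1 | step 2 | tert-butyl (E)-3-(2,4,6-trimethoxyphenyl)prop-2-enoate | COc1cc(OC)c(/C=C/C(=O)OC(C)(C)C)c(OC)c1
F2 | step 2 | tert-butyl (R)-3-(4,4,5,5-tetramethyl-1,3,2-dioxaborolan-2-yl)-3-(2,4,6-trimethoxyphenyl)propanoate | CC(C)(C)OC(=O)C[C@@H](B1OC(C)(C)C(C)(C)O1)c1c(OC)cc(OC)cc1OC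
F3 | step 3 | tert-butyl (S)-3-(3-formyl-2,4,6-trimethoxyphenyl)-3-(4-methoxyphenyl)propanoate | CC(C)(C)OC(=O)C[C@@H](c1ccc(OC)cc1)c1c(OC)cc(OC)c(C=O)c1OC
F4 | step 3 | tert-butyl (3S)-3-[3-(1-hydroxy-3-phenylpropyl)-2,4,6-trimethoxyphenyl]-3-(4-methoxyphenyl)propanoate | CC(C)(C)OC(=O)C[C@@H](c1ccc(OC)cc1)c1c(OC)cc(OC)c(C(O)CCc2ccccc2)c1OC
F5 | step 4 | (S)-5,7-dihydroxy-4-(4-hydroxyphenyl)-3,4-dihydro-2H-chromen-2-one | O=C1C[C@@H](c2ccc(O)cc2)c2c(O)cc(O)cc2O1
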